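**Plan** (labdane numbering: ring A = C1–C5, C10; ring B = C5–C10; C17 on C8, C18/C19 on C4, C20 on C10, chain C11–C16)
1. Cuts: acetates and C15 silyl ether off; C7–OH back to a 6β-hydroxy-7-ketone; C9–C11 by 1,2-addition plus oxidative 1,3-transposition from a 9-ketone and a C11–C16 homoallyl iodide; C6–O by γ-oxidation; ring A at C3–C4 (helper ester on C2); C10–C1 and C10–C20 by enolate alkylations, back to (R)-carvone.
2. Forward: ring B is the carvone ring (its C=O is C9, its C-methyl carbon is C8 with C17, its isopropenyl is C4/C18/C19). Ring A is closed last (step 7); then C6 oxidation, side chain, C7.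
3. Enabling feature: the gem-dimethyl quaternary C4 of ring A next to the C5 methine is an isopropenyl group plus one hydrogen atom. H-atom transfer gives the tertiary C4 radical, which closes C3–C4 onto a 2-(methoxycarbonyl)allyl arm on C10 (C1–C3); the C2 ester is removed by Barton decarboxylation.
4. Stereochemistry: C5 from (R)-carvone; C10 by alkylation anti to the isopropenyl; C6 by α-face hydride on a 6-ketone; C7 by hydride delivered from the 6β-OH; 13E by syn-carboalumination.

Key step: step 7

Remark: centres formed without control and erased later (C6 of 9 in carvone numbering; C2 of 13–16) are left open in the SMILES; these compounds are epimer mixtures and are carried on as such. The target is (5S,6S,7S,10S), i.e. 6β,7α-diacetoxy with 5α-H and 10β-CH3.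

**Side chain (C11–C16)**

Step 1
Reactants: 1 tert-butyl(but-3-yn-1-yloxy)dimethylsilane
Product: 3 (E)-5-[(tert-butyldimethylsilyl)oxy]-3-methylpent-2-en-1-ol, via alkenyldimethylalane 2 (not isolated)
Conditions: AlMe3 (2 equiv), Cp2ZrCl2 (20 mol%), CH2Cl2, 0 °C → rt; then n-BuLi, (CH2O)n, THF, −78 °C → rt; aq. work-up
Reagents that add atoms: trimethylaluminium C[Al](C)C; formaldehyde (as paraformaldehyde) C=O
Why: Negishi carboalumination adds CH3–Al syn across the alkyne with methyl on the internal carbon, and the alkenyl–Al bond (as the ate complex) is hydroxymethylated with retention, which fixes the 13E geometry.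

Step 2
Reactants: 3 (E)-5-[(tert-butyldimethylsilyl)oxy]-3-methylpent-2-en-1-ol
Product: 4 (E)-1-[(tert-butyldiphenylsilyl)oxy]-5-[(tert-butyldimethylsilyl)oxy]-3-methylpent-2-ene
Conditions: TBDPSCl, imidazole, DMF, rt
Reagents that add atoms: tert-butyldiphenylsilyl chloride CC(C)(C)[Si](Cl)(c1ccccc1)c1ccccc1
Why: imidazole-promoted silylation of the primary allylic alcohol; no stereocentre is involved.

Step 3
Reactants: 4 (E)-1-[(tert-butyldiphenylsilyl)oxy]-5-[(tert-butyldimethylsilyl)oxy]-3-methylpent-2-ene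
Product: 5 (E)-5-[(tert-butyldiphenylsilyl)oxy]-3-methylpent-3-en-1-ol
Conditions: PPTS (cat.), EtOH, rt → 40 °C
Reagents that add atoms: none
Why: acid-catalysed solvolysis should remove the far more acid-labile primary TBS ether and leave the TBDPS ether (orthogonal silyl ether cleavage).

Step 4
Reactants: 5 (E)-5-[(tert-butyldiphenylsilyl)oxy]-3-methylpent-3-en-1-ol
Product: 6 (E)-tert-butyl[(5-iodo-3-methylpent-2-en-1-yl)oxy]diphenylsilane
Conditions: I2, PPh3, imidazole, CH2Cl2, 0 °C
Reagents that add atoms: iodine II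
Why: Appel-type iodination of the primary alcohol through the alkoxyphosphonium iodide; the E alkene and the silyl ether are not touched.

**Main line**

Step 5
Reactants: 7 (R)-(−)-carvone
Product: 9 (5R)-2,6-dimethyl-5-(prop-1-en-2-yl)cyclohex-2-en-1-one (6-methylcarvone; C6 epimers), via carvone lithium enolate 8 (not isolated)
Conditions: LDA, THF, −78 °C; MeI, −78 → 0 °C
Reagents that add atoms: iodomethane CI
Why: kinetic α′-deprotonation gives the cross-conjugated enolate, which is C-methylated (this methyl is C20); the new centre is planarised again in step 6, so its configuration does not matter.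

Step 6
Reactants: 9 (5R)-2,6-dimethyl-5-(prop-1-en-2-yl)cyclohex-2-en-1-one; 10 methyl 2-(bromomethyl)acrylate
Product: 12 methyl 2-{[(1S,6S)-1,3-dimethyl-2-oxo-6-(prop-1-en-2-yl)cyclohex-3-en-1-yl]methyl}prop-2-enoate, via lithium enolate 11 (not isolated)
Conditions: LDA, THF, −78 → −10 °C; then 10, −78 °C → rt
Reagents that add atoms: none
Why: enolate alkylation with the allylic bromide (SN2 and SN2′ give the same product); the electrophile should enter anti to the adjacent isopropenyl group (held pseudoaxial by A1,2 strain with the enolate methyl), so C10 carries the arm trans and the methyl cis to the isopropenyl, which is the 10β-methyl/trans-fusion arrangement.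

Step 7
Reactants: 12 methyl 2-{[(1S,6S)-1,3-dimethyl-2-oxo-6-(prop-1-en-2-yl)cyclohex-3-en-1-yl]methyl}prop-2-enoate
Product: 13 methyl (4aS,8aS)-4,4,7,8a-tetramethyl-8-oxo-1,2,3,4,4a,5,8,8a-octahydronaphthalene-2-carboxylate (C2 epimers)
Conditions: Fe(acac)3 (30 mol%), PhSiH3, EtOH–(CH2OH)2, 60 °C, dilute
Reagents that add atoms: none
Why: An iron hydride formed from Fe(acac)3 and PhSiH3 should transfer a hydrogen atom to the CH2 of the isopropenyl group, giving the tertiary C4 radical with C18 and C19 already in place; this nucleophilic radical adds to the unsubstituted β-carbon (C3) of the acrylate arm, and the α-ester radical at C2 is reduced by Fe(II) and protonated by ethanol. The closest known reaction type is the iron-mediated reductive olefin coupling (H-atom-transfer-initiated Giese addition) in its intramolecular form. Ring A (C1–C5, C10) closes by 6-endo-trig formation of C3–C4; 5-exo attack on the ester-bearing C2 would join two fully substituted carbons against the polarity of the acceptor and should not compete. The only new stereocentre is C2, which is not controlled and is erased in step 9; C5 and C10 already carry the two arms trans (diequatorial in the half-chair), so the ring fusion can only be trans. The step needs H-atom transfer to the isopropenyl group and not to the acrylate or the enone; the electron-rich, unhindered 1,1-disubstituted alkene is the best hydrogen acceptor while the electron-poor alkenes act as radical acceptors, and the intramolecular addition should outrun reduction of the tertiary radical.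

Step 8
Reactants: 13 methyl (4aS,8aS)-4,4,7,8a-tetramethyl-8-oxo-1,2,3,4,4a,5,8,8a-octahydronaphthalene-2-carboxylate
Product: 14 (4aS,8aS)-4,4,7,8a-tetramethyl-8-oxo-1,2,3,4,4a,5,8,8a-octahydronaphthalene-2-carboxylic acid (C2 epimers)
Conditions: LiOH, THF/MeOH/H2O, rt; then 1 M HCl
Reagents that add atoms: lithium hydroxide [Li+].[OH-]
Why: saponification of an unhindered secondary methyl ester; epimerisation at C2 is irrelevant and the enone is stable to the conditions.

Step 9
Reactants: 14 (4aS,8aS)-4,4,7,8a-tetramethyl-8-oxo-1,2,3,4,4a,5,8,8a-octahydronaphthalene-2-carboxylic acid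
Product: 17 (4aS,8aS)-2,5,5,8a-tetramethyl-4a,5,6,7,8,8a-hexahydronaphthalen-1(4H)-one, via acid chloride 15 (not isolated), via Barton ester 16 (not isolated)
Conditions: (COCl)2, cat. DMF, CH2Cl2, 0 °C → rt; then 2-mercaptopyridine N-oxide sodium salt, DMAP (cat.), t-BuSH, PhH, hν (W lamp), rt
Reagents that add atoms: none
Why: Barton reductive decarboxylation: the thiohydroxamate ester fragments to CO2 and the secondary C2 radical, which takes hydrogen from t-BuSH; this removes the helper group and the uncontrolled C2 centre in one operation.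

Step 10
Reactants: 17 (4aS,8aS)-2,5,5,8a-tetramethyl-4a,5,6,7,8,8a-hexahydronaphthalen-1(4H)-one
Product: 18 (4aS,8aS)-2,5,5,8a-tetramethyl-4a,5,6,7,8,8a-hexahydronaphthalene-1,4-dione
Conditions: Rh2(cap)4 (1 mol%), t-BuOOH, K2CO3, CH2Cl2, rt
Reagents that add atoms: tert-butyl hydroperoxide CC(C)(C)OO
Why: catalytic allylic C–H oxidation of an enone to the 1,4-enedione by tert-butylperoxyl radicals; C6 is the only methylene that is both allylic and γ to the carbonyl, and the trans fusion at C5 is the stable one.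

Step 11
Reactants: 18 (4aS,8aS)-2,5,5,8a-tetramethyl-4a,5,6,7,8,8a-hexahydronaphthalene-1,4-dione
Product: 19 (4R,4aS,8aS)-4-hydroxy-2,5,5,8a-tetramethyl-4a,5,6,7,8,8a-hexahydronaphthalen-1(4H)-one (6β-OH in labdane numbering)
Conditions: NaBH4 (0.3 equiv), CeCl3·7H2O, MeOH, −78 °C
Reagents that add atoms: none
Why: Luche 1,2-reduction; the C9 carbonyl is shielded by quaternary C10 and the C8 methyl (ketoisophorone-type regioselectivity), and hydride should reach C6 from the α face because the β face is closed by the syn-axial methyls on C10 and C4, giving the axial 6β-alcohol.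

Step 12
Reactants: 19 (4R,4aS,8aS)-4-hydroxy-2,5,5,8a-tetramethyl-4a,5,6,7,8,8a-hexahydronaphthalen-1(4H)-one
Product: 20 (4R,4aS,8aS)-2,5,5,8a-tetramethyl-4-[(triethylsilyl)oxy]-4a,5,6,7,8,8a-hexahydronaphthalen-1(4H)-one
Conditions: TESOTf, 2,6-lutidine, CH2Cl2, 0 °C
Reagents that add atoms: triethylsilyl trifluoromethanesulfonate CC[Si](CC)(CC)OS(=O)(=O)C(F)(F)F
Why: silyl triflates silylate hindered axial alcohols; the ether protects the 6β-oxygen from the organolithium and from chromium(VI).

Step 13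
Reactants: 6 (E)-tert-butyl[(5-iodo-3-methylpent-2-en-1-yl)oxy]diphenylsilane; 20 (4R,4aS,8aS)-2,5,5,8a-tetramethyl-4-[(triethylsilyl)oxy]-4a,5,6,7,8,8a-hexahydronaphthalen-1(4H)-one
Product: 22 (13E)-15-(tert-butyldiphenylsilyloxy)-6β-(triethylsilyloxy)labda-7,13-dien-9-ol, via homoallyllithium 21 (not isolated)
Conditions: 6, t-BuLi (2.1 equiv), Et2O/pentane, −78 °C; then 20, THF, −78 → −20 °C; H2O
Reagents that add atoms: none
Why: lithium–iodine exchange followed by 1,2-addition of a primary alkyllithium to the enone carbonyl (C10 has no α-hydrogen); attack is expected anti to the angular methyl (9β-OH), and this centre is erased in step 14.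

Step 14
Reactants: 22 (13E)-15-(tert-butyldiphenylsilyloxy)-6β-(triethylsilyloxy)labda-7,13-dien-9-ol
Product: 23 (13E)-15-(tert-butyldiphenylsilyloxy)-6β-(triethylsilyloxy)labda-8,13-dien-7-one
Conditions: PCC, NaOAc, 4 Å MS, CH2Cl2, rt
Reagents that add atoms: pyridinium chlorochromate [O-][Cr](=O)(=O)Cl.c1cc[nH+]cc1
Why: Babler–Dauben oxidative transposition: the chromate ester of the tertiary allylic alcohol undergoes a [3,3] shift to C7 (the C7 oxygen comes from chromium) and is oxidised to the enone, which places the double bond at C8=C9 with C17 and the side chain on it.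

Step 15
Reactants: 23 (13E)-15-(tert-butyldiphenylsilyloxy)-6β-(triethylsilyloxy)labda-8,13-dien-7-one
Product: 24 (13E)-15-(tert-butyldiphenylsilyloxy)-6β-hydroxylabda-8,13-dien-7-one
Conditions: PPTS (cat.), MeOH/CH2Cl2, 0 °C → rt
Reagents that add atoms: none
Why: acidic methanolysis removes the TES ether, which is several orders of magnitude more acid-labile than the primary TBDPS ether; C6 is not epimerised under these mild conditions.

Step 16
Reactants: 24 (13E)-15-(tert-butyldiphenylsilyloxy)-6β-hydroxylabda-8,13-dien-7-one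
Product: 25 (13E)-15-(tert-butyldiphenylsilyloxy)labda-8,13-diene-6β,7α-diol
Conditions: Me4NBH(OAc)3, AcOH/MeCN, −20 °C → rt
Reagents that add atoms: none
Why: Saksena–Evans hydroxyl-directed reduction: the borohydride exchanges an acetate for the axial 6β-oxygen, which sits over the β face of the C7 carbonyl and delivers hydride there, so the new hydroxyl is pushed to the α face (trans-diaxial 6β,7α-diol); the reagent does not reduce unbound enones.

Step 17
Reactants: 25 (13E)-15-(tert-butyldiphenylsilyloxy)labda-8,13-diene-6β,7α-diol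
Product: 26 (13E)-15-(tert-butyldiphenylsilyloxy)labda-8,13-diene-6β,7α-diyl diacetate
Conditions: Ac2O, DMAP, pyridine, rt → 50 °C
Reagents that add atoms: acetic anhydride CC(=O)OC(C)=O
Why: DMAP-catalysed O-acetylation of both secondary alcohols with retention at C6 and C7; warming is planned for the hindered axial 6β-OH.

Step 18
Reactants: 26 (13E)-15-(tert-butyldiphenylsilyloxy)labda-8,13-diene-6β,7α-diyl diacetate
Product: 27 (13E)-15-hydroxylabda-8,13-diene-6β,7α-diyl diacetate (target)
Conditions: HF·pyridine, pyridine, THF, 0 °C → rt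
Reagents that add atoms: none
Why: fluoride cleavage of the primary TBDPS ether; acetates, the allylic C7 ester and both alkenes are stable to buffered HF·pyridine, so no acyl migration or hydrolysis is expected.

**Compound list**
1 | tert-butyl(but-3-yn-1-yloxy)dimethylsilane | C#CCCO[Si](C)(C)C(C)(C)C | starting material
2 | (E)-{4-[(tert-butyldimethylsilyl)oxy]-2-methylbut-1-en-1-yl}dimethylaluminium (not isolated) | C[Al](C)/C=C(\C)CCO[Si](C)(C)C(C)(C)C | intermediate
3 | (E)-5-[(tert-butyldimethylsilyl)oxy]-3-methylpent-2-en-1-ol | OC/C=C(\C)CCO[Si](C)(C)C(C)(C)C | intermediate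
4 | (E)-1-[(tert-butyldiphenylsilyl)oxy]-5-[(tert-butyldimethylsilyl)oxy]-3-methylpent-2-ene | CC(C)(C)[Si](c1ccccc1)(c1ccccc1)OC/C=C(\C)CCO[Si](C)(C)C(C)(C)C | intermediate
5 | (E)-5-[(tert-butyldiphenylsilyl)oxy]-3-methylpent-3-en-1-ol | OCC/C(C)=C/CO[Si](c1ccccc1)(c1ccccc1)C(C)(C)C | intermediate
6 | (E)-tert-butyl[(5-iodo-3-methylpent-2-en-1-yl)oxy]diphenylsilane | ICC/C(C)=C/CO[Si](c1ccccc1)(c1ccccc1)C(C)(C)C | intermediate
7 | (R)-(−)-carvone | CC1=CC[C@H](CC1=O)C(C)=C | starting material
8 | lithium cross-conjugated enolate of carvone (not isolated) | [Li]OC1=C[C@H](C(C)=C)CC=C1C | intermediate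
9 | (5R)-2,6-dimethyl-5-(prop-1-en-2-yl)cyclohex-2-en-1-one, C6 epimers | CC1=CC[C@H](C(C)C1=O)C(C)=C | intermediate
10 | methyl 2-(bromomethyl)acrylate | COC(=O)C(=C)CBr | starting material
11 | lithium enolate of 9 (not isolated) | [Li]OC1=C(C)[C@H](C(C)=C)CC=C1C | intermediate
12 | methyl 2-{[(1S,6S)-1,3-dimethyl-2-oxo-6-(prop-1-en-2-yl)cyclohex-3-en-1-yl]methyl}prop-2-enoate | C1C=C(C)C(=O)[C@@](C)(CC(=C)C(=O)OC)[C@@H]1C(C)=C | intermediate
13 | methyl (4aS,8aS)-4,4,7,8a-tetramethyl-8-oxo-1,2,3,4,4a,5,8,8a-octahydronaphthalene-2-carboxylate, C2 epimers | C1C=C(C)C(=O)[C@@]2(C)CC(C(=O)OC)CC(C)(C)[C@H]12 | intermediate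
14 | (4aS,8aS)-4,4,7,8a-tetramethyl-8-oxo-1,2,3,4,4a,5,8,8a-octahydronaphthalene-2-carboxylic acid, C2 epimers | C1C=C(C)C(=O)[C@@]2(C)CC(C(=O)O)CC(C)(C)[C@H]12 | intermediate
15 | acid chloride of 14 (not isolated) | C1C=C(C)C(=O)[C@@]2(C)CC(C(=O)Cl)CC(C)(C)[C@H]12 | intermediate
16 | 2-thioxopyridin-1(2H)-yl ester of 14 (Barton ester, not isolated) | C1C=C(C)C(=O)[C@@]2(C)CC(C(=O)ON3C=CC=CC3=S)CC(C)(C)[C@H]12 | intermediate
17 | (4aS,8aS)-2,5,5,8a-tetramethyl-4a,5,6,7,8,8a-hexahydronaphthalen-1(4H)-one | C1C=C(C)C(=O)[C@@]2(C)CCCC(C)(C)[C@H]12 | intermediate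
18 | (4aS,8aS)-2,5,5,8a-tetramethyl-4a,5,6,7,8,8a-hexahydronaphthalene-1,4-dione | O=C1C=C(C)C(=O)[C@@]2(C)CCCC(C)(C)[C@H]12 | intermediate
19 | (4R,4aS,8aS)-4-hydroxy-2,5,5,8a-tetramethyl-4a,5,6,7,8,8a-hexahydronaphthalen-1(4H)-one | O[C@@H]1C=C(C)C(=O)[C@@]2(C)CCCC(C)(C)[C@H]12 | intermediate
20 | (4R,4aS,8aS)-2,5,5,8a-tetramethyl-4-[(triethylsilyl)oxy]-4a,5,6,7,8,8a-hexahydronaphthalen-1(4H)-one | CC[Si](CC)(CC)O[C@@H]1C=C(C)C(=O)[C@@]2(C)CCCC(C)(C)[C@H]12 | intermediate
21 | (E)-{5-[(tert-butyldiphenylsilyl)oxy]-3-methylpent-3-en-1-yl}lithium (not isolated) | [Li]CC/C(C)=C/CO[Si](c1ccccc1)(c1ccccc1)C(C)(C)C | intermediate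
22 | (13E)-15-(tert-butyldiphenylsilyloxy)-6β-(triethylsilyloxy)labda-7,13-dien-9-ol (9β-OH expected) | CC[Si](CC)(CC)O[C@@H]1C=C(C)[C@@](O)(CC/C(C)=C/CO[Si](c3ccccc3)(c3ccccc3)C(C)(C)C)[C@@]2(C)CCCC(C)(C)[C@H]12 | intermediate
23 | (13E)-15-(tert-butyldiphenylsilyloxy)-6β-(triethylsilyloxy)labda-8,13-dien-7-one | CC[Si](CC)(CC)O[C@@H]1C(=O)C(C)=C(CC/C(C)=C/CO[Si](c3ccccc3)(c3ccccc3)C(C)(C)C)[C@@]2(C)CCCC(C)(C)[C@H]12 | intermediate
24 | (13E)-15-(tert-butyldiphenylsilyloxy)-6β-hydroxylabda-8,13-dien-7-one | O[C@@H]1C(=O)C(C)=C(CC/C(C)=C/CO[Si](c3ccccc3)(c3ccccc3)C(C)(C)C)[C@@]2(C)CCCC(C)(C)[C@H]12 | intermediate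
25 | (13E)-15-(tert-butyldiphenylsilyloxy)labda-8,13-diene-6β,7α-diol | O[C@@H]1[C@@H](O)C(C)=C(CC/C(C)=C/CO[Si](c3ccccc3)(c3ccccc3)C(C)(C)C)[C@@]2(C)CCCC(C)(C)[C@H]12 | intermediate
26 | (13E)-15-(tert-butyldiphenylsilyloxy)labda-8,13-diene-6β,7α-diyl diacetate | CC(=O)O[C@@H]1[C@@H](OC(C)=O)C(C)=C(CC/C(C)=C/CO[Si](c3ccccc3)(c3ccccc3)C(C)(C)C)[C@@]2(C)CCCC(C)(C)[C@H]12 | intermediate
27 | (5S,6S,7S,10S,13E)-15-hydroxylabda-8,13-diene-6,7-diyl diacetate (6β,7α) | CC(=O)O[C@@H]1[C@@H](OC(C)=O)C(C)=C(CC/C(C)=C/CO)[C@@]2(C)CCCC(C)(C)[C@H]12 | target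

**Count**
Total steps: 18. Longest linear sequence: 14 (steps 5–18, from (R)-carvone).

**Steps most likely to fail**

Step 7. Hydrogen-atom transfer may go to the acrylate or the enone instead of the isopropenyl group, or the tertiary radical may be reduced before it cyclises. The fallback sets out from 12 and separates radical generation from any metal hydride. Markovnikov addition of HBr (1.05 equiv, 33% in AcOH, CH2Cl2, −20 °C; the classical carvone hydrobromide reaction) should give the tertiary bromide methyl 2-{[(1S,6R)-6-(2-bromopropan-2-yl)-1,3-dimethyl-2-oxocyclohex-3-en-1-yl]methyl}prop-2-enoate F1. Slow addition of Bu3SnH/AIBN in benzene at 80 °C then abstracts bromine and the same C4 radical closes 6-endo onto the acrylate in a tin-hydride Giese cyclisation. The route is rejoined at 13.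

Step 16. Hydride delivery from the hindered axial 6β-oxygen may be slow, and uncomplexed hydride would attack the α face and give the wrong C7 epimer. The fallback sets out from 23 and accepts external α-face attack. Luche reduction should give (13E)-15-(tert-butyldiphenylsilyloxy)-6β-(triethylsilyloxy)labda-8,13-dien-7β-ol F3. Mitsunobu inversion (PPh3, DIAD, AcOH) would give (13E)-15-(tert-butyldiphenylsilyloxy)-6β-(triethylsilyloxy)labda-8,13-dien-7α-yl acetate F4. PPTS/MeOH would then give (13E)-15-(tert-butyldiphenylsilyloxy)-6β-hydroxylabda-8,13-dien-7α-yl acetate F5, and acetylation (Ac2O, DMAP) rejoins the route at 26.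

Step 14. The hindered tertiary allylic alcohol may dehydrate to dienes, or the chromate ester may fail to migrate next to the bulky 6β-silyloxy group. The fallback sets out from 22 and separates transposition from oxidation. A rhenium(VII) catalyst (Ph3SiOReO3, Et2O, −50 → 0 °C) should isomerise 22 to the more stable secondary allylic alcohol with the tetrasubstituted alkene, (13E)-15-(tert-butyldiphenylsilyloxy)-6β-(triethylsilyloxy)labda-8,13-dien-7-ol (C7 epimers) F2. Dess–Martin oxidation of this alcohol rejoins the route at 23.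

**Further compounds**
F1 | step 7 | methyl 2-{[(1S,6R)-6-(2-bromopropan-2-yl)-1,3-dimethyl-2-oxocyclohex-3-en-1-yl]methyl}prop-2-enoate | C1C=C(C)C(=O)[C@@](C)(CC(=C)C(=O)OC)[C@@H]1C(C)(C)Br
F2 | step 14 | (13E)-15-(tert-butyldiphenylsilyloxy)-6β-(triethylsilyloxy)labda-8,13-dien-7-ol (C7 epimers) | CC[Si](CC)(CC)O[C@@H]1C(O)C(C)=C(CC/C(C)=C/CO[Si](c3ccccc3)(c3ccccc3)C(C)(C)C)[C@@]2(C)CCCC(C)(C)[C@H]12
F3 | step 16 | (13E)-15-(tert-butyldiphenylsilyloxy)-6β-(triethylsilyloxy)labda-8,13-dien-7β-ol | CC[Si](CC)(CC)O[C@@H]1[C@H](O)C(C)=C(CC/C(C)=C/CO[Si](c3ccccc3)(c3ccccc3)C(C)(C)C)[C@@]2(C)CCCC(C)(C)[C@H]12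
F4 | step 16 | (13E)-15-(tert-butyldiphenylsilyloxy)-6β-(triethylsilyloxy)labda-8,13-dien-7α-yl acetate | CC[Si](CC)(CC)O[C@@H]1[C@@H](OC(C)=O)C(C)=C(CC/C(C)=C/CO[Si](c3ccccc3)(c3ccccc3)C(C)(C)C)[C@@]2(C)CCCC(C)(C)[C@H]12
F5 | step 16 | (13E)-15-(tert-butyldiphenylsilyloxy)-6β-hydroxylabda-8,13-dien-7α-yl acetate | O[C@@H]1[C@@H](OC(C)=O)C(C)=C(CC/C(C)=C/CO[Si](c3ccccc3)(c3ccccc3)C(C)(C)C)[C@@]2(C)CCCC(C)(C)[C@H]12
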